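The numbers in the tables were computed on assumed constants; scatter was added.

the same everywhere: free monomer 0.037 M; initiator 0.54 mol%; impurity 0.18 mM
- red: transfer agent 0.18 mM; run made earlier
- amber: transfer agent 0.74 mM; run made earlier
- flask: transfer agent 0.370 mM; time 15 min

- red (time / min: monomer in chains / %, free monomer / %): 1.00: 0.3, 100.9; 3.00: 5.6, 97.7; 6.00: 8.2, 90.4; 10.0: 15.6, 86.4
- amber (time / min: monomer in chains / %, free monomer / %): 1.00: 0, 100.0; 3.00: 4.5, 96.1; 6.00: 8.5, 89.5; 10.0: 16.5, 85.5

(each reading ± 1 percentage point)

1. average number of monomer units in a chain (chains begun, living or dead) at 15 min
2. part of the free monomer that has reacted at 15 min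

- the average divides the monomer in chains by the number of chains begun, living and dead together
- the earlier runs were read with a standard deviation of 1 percentage point
- candidate steps: free monomer + living end -> monomer in chains + living end; free monomer + initiator -> living end + monomer in chains; initiator + impurity -> spent initiator; living end + transfer agent -> dead chain
- the earlier runs do not show the number of chains; that part of a forecast is a guess

**Ratio turned round.** The ratio of impurity to initiator charged to the flask is 0.901. This reckoning assumes that impurity spends initiator one for one ahead of chain starts, so in this reckoning a stalled flask is one where that ratio reaches one. The flask stands short of that by the initiator charged less the impurity charged, the margin 0.0198 mM, which is taken as the number of chains begun.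

**Mean curve.** The red and amber runs differ 4.11-fold in transfer agent, yet their readings at 10.0 min stand 0.9 percentage points apart in monomer in chains, against a scatter of 1 point, so the reckoning holds living ends steady and treats free monomer as pseudo-first-order. The mean of their readings at 10.0 min is a loss of 15.1%, which gives a rate constant of 0.0163 /min and 21.7% reacted at 15 min. A straight line gives 22.6%, a gap of 0.90 points. Reacted monomer over the margin then gives 406 units per chain, the value this reckoning commits to.

**Result.** The forecast gave 100 units and 22%, calling the first “a guess near 100”. The flask gives 336 units and 21.6%.

    free monomer + living end → monomer in chains + living end, rate k1*[living end]*[free monomer] (k = 13.4 /M/s)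
    free monomer + initiator → living end + monomer in chains (k = 0.160 /M/s)
    initiator + impurity → spent initiator (k = 941 /M/s)
    living end + transfer agent → dead chain (kL = 0.651 /M/s)

**Margin checked.** In the flask, as charged, each initiator is taken by impurity at 0.169 /s and by free monomer at 0.00592 /s, a ratio of 28.5. Living ends and dead chains of the flask together reach 0.0237 mM at 15 min, 1.20 times the margin. In the neighbour flask with 7.2 × 10⁻⁵ M of impurity, the margin is 0.128 mM, which scales the rate constant to 0.105 /min and gives 79.4% and 230 units per chain. The simulation of that flask gives 67.3% and 201 units.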